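Numbering (daucane): ring A = cyclopentane C1–C5 (C1 quaternary with CH3-15, C4 with OH and isopropyl, C5 = ring-fusion CH). Ring B = cycloheptane C1, C5, C6 (O-vanilloyl), C7, C8 (=C14H2), C9 (OH), C10. α = face of H5, β = face of CH3-15.
Cuts, in retrosynthetic order: phenol O–Si; C9–O (allylic C–H oxidation); ester O6–C(=O)Ar; C6–C7 (opens ring B); C4–isopropyl; C5–C6; C1–C15; C1–C10.
Enabling feature: in ring B the C6 carbinol is homoallylic to the exocyclic C8=C14 bond (O–C6–C7–C8=C14), the retron of a type 2 carbonyl-ene reaction. A C6 aldehyde on C5 and a 2-methylallyl terminus (C7H2=C8–C14H3) on the C1 side chain give ring B, the C6 stereocentre and the exocyclic methylene in one event.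
Forward order: ring A is bought as 3-ethoxycyclopentenone and loaded at C1, C5 and C4. Ring B is closed last; the ester, the C9 hydroxyl group and the free phenol follow.
Stereochemistry: C1 comes from a copper-catalysed asymmetric conjugate addition of Me3Al. C5 is set by attack anti to the longer C1 chain and C4 by attack anti to the C5 substituent. C6 comes from the chair-like ene transition state, and C9 from oxidation on the α face.

Key step: step 6

Assumption: the chiral ligand of step 2 is taken to deliver methyl to the enone face that gives the (S)-configured quaternary carbon of 7. If the sense of induction proves opposite, the antipodal ligand is used.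

Step 1
Reactants: 1 4-bromo-2-methylbut-1-ene; 2 3-ethoxycyclopent-2-en-1-one
Product: 5 3-(3-methylbut-3-en-1-yl)cyclopent-2-en-1-one, via Grignard reagent 3 (not isolated), via magnesium alkoxide 4 (not isolated)
Conditions: 1, Mg, THF, 40 °C; 2, THF, 0 °C; then 1 M HCl, rt
Reagents that add atoms: water, O
Why: Stork–Danheiser sequence: the Grignard reagent adds 1,2 to the vinylogous ester, and aqueous acid ionises the tertiary allylic alcohol and hydrolyses the enol ether, which transposes the carbonyl group and forms the C1–C10 bond without creating a stereocentre.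

Step 2
Reactants: 5 3-(3-methylbut-3-en-1-yl)cyclopent-2-en-1-one
Product: 7 (S)-triethyl{[3-methyl-3-(3-methylbut-3-en-1-yl)cyclopent-1-en-1-yl]oxy}silane, via dimethylaluminium enolate 6 (not isolated)
Conditions: Me3Al, Cu(OTf)2 (5 mol %), chiral sulfonate-bearing imidazolinium salt (carbene precursor, 5 mol %), THF, −78 to −30 °C; then Et3SiOTf, −78 to 0 °C
Reagents that add atoms: trimethylaluminium, C[Al](C)C; triethylsilyl trifluoromethanesulfonate, CC[Si](CC)(CC)OS(=O)(=O)C(F)(F)F
Why: Copper-catalysed asymmetric conjugate addition of Me3Al to a β-alkyl cyclopentenone, a known route to quaternary carbons, sets C1 through face selection by the chiral carbene ligand on copper, and O-silylation of the aluminium enolate stores the C4=C5 enolate regiochemistry.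

Step 3
Reactants: 7 (S)-triethyl{[3-methyl-3-(3-methylbut-3-en-1-yl)cyclopent-1-en-1-yl]oxy}silane
Product: 8 (2S,3S)-2-(dimethoxymethyl)-3-methyl-3-(3-methylbut-3-en-1-yl)cyclopentan-1-one
Conditions: HC(OMe)3, TMSOTf (10 mol %), CH2Cl2, −78 °C
Reagents that add atoms: trimethyl orthoformate, COC(OC)OC
Why: Mukaiyama-type reaction of a silyl enol ether with an orthoformate: the small dimethoxycarbenium ion should attack C5 anti to the longer C1 chain (cis to CH3-15), which is also the thermodynamic arrangement of this epimerisable centre, while the far less nucleophilic 1,1-disubstituted alkene stays untouched.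

Step 4
Reactants: 8 (2S,3S)-2-(dimethoxymethyl)-3-methyl-3-(3-methylbut-3-en-1-yl)cyclopentan-1-one
Product: 9 (1R,2R,3S)-2-(dimethoxymethyl)-3-methyl-3-(3-methylbut-3-en-1-yl)-1-(propan-2-yl)cyclopentan-1-ol
Conditions: iPrMgCl, anhydrous CeCl3, THF, −78 to 0 °C; then water
Reagents that add atoms: isopropylmagnesium chloride, CC(C)[Mg]Cl
Why: Organocerium 1,2-addition, chosen because it suppresses enolisation, β-hydride reduction and loss of methanol from the β-keto acetal, should deliver isopropyl to C4 from the α face, anti to the adjacent C5 substituent and to CH3-15, so that the new hydroxyl group is β and cis to C6.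

Step 5
Reactants: 9 (1R,2R,3S)-2-(dimethoxymethyl)-3-methyl-3-(3-methylbut-3-en-1-yl)-1-(propan-2-yl)cyclopentan-1-ol
Product: 11 (1R,2R,5S)-5-methyl-5-(3-methylbut-3-en-1-yl)-2-(propan-2-yl)-2-[(triethylsilyl)oxy]cyclopentane-1-carbaldehyde, via lutidinium salt 10 (not isolated)
Conditions: Et3SiOTf (3.5 equiv), 2,6-lutidine (5 equiv), CH2Cl2, 0 °C; then water
Reagents that add atoms: triethylsilyl trifluoromethanesulfonate, CC[Si](CC)(CC)OS(=O)(=O)C(F)(F)F; water, O
Why: Silyl triflate and 2,6-lutidine silylate the tertiary alcohol and convert the dimethyl acetal through its lutidinium salt into the aldehyde on addition of water, a known non-acidic acetal cleavage that avoids dehydration, retro-aldol cleavage and C5 epimerisation of the β-oxygenated aldehyde.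

Step 6
Reactants: 11 (1R,2R,5S)-5-methyl-5-(3-methylbut-3-en-1-yl)-2-(propan-2-yl)-2-[(triethylsilyl)oxy]cyclopentane-1-carbaldehyde
Product: 13 dauc-8(14)-ene-4β,6α-diol, via 4-O-triethylsilyl ether 12 (not isolated)
Conditions: Me2AlCl (2 equiv), CH2Cl2, −78 to −20 °C; aq. potassium sodium tartrate; crude 12, TBAF, THF, 0 °C to rt
Reagents that add atoms: none
Why: Me2AlCl binds the C6 aldehyde oxygen, the terminal alkene carbon C7 attacks C6 while charge builds at the tertiary C8, and a C14 methyl hydrogen passes to oxygen through a six-centre array, after which loss of methane from the aluminium alcohol complex makes the step irreversible. The closest known reaction type is the Lewis-acid-promoted type 2 intramolecular carbonyl-ene (Prins-type) cyclisation of aldehydes that carry a 1,1-disubstituted alkene, established for six- and seven-membered rings. Ring B closes in a 7-exo-trig mode at the carbonyl group, with C8 and its tether inside the new ring, so that C14 is left as the exocyclic methylene. The only new stereocentre, C6, is controlled by the ring A stereocentres: in the chair-like transition state the aluminium-bound oxygen takes the equatorial site with H6 anti to H5, because the alternative places it syn-axial to CH3-15, and this should give the 6α-alcohol. The step needs proton loss from C14 and not from C9, which the geometry of the six-centre hydrogen transfer secures, and it needs cyclisation to outrun methyl transfer from aluminium, which the quaternary C1 (Thorpe–Ingold effect) and the trans arrangement of the two arms on ring A favour, while the C4 silyl ether keeps the aldehyde from retro-aldol cleavage and dehydration. Fluoride then takes this helper off crude 12.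

Step 7
Reactants: 14 vanillic acid
Product: 16 4-[(tert-butyldimethylsilyl)oxy]-3-methoxybenzoic acid, via bis-silyl derivative 15 (not isolated)
Conditions: TBSCl (2.5 equiv), imidazole, DMF, rt; then AcOH–THF–H2O, rt
Reagents that add atoms: tert-butyldimethylsilyl chloride, CC(C)(C)[Si](C)(C)Cl
Why: Standard silylation of phenol and acid followed by selective hydrolysis of the labile silyl ester leaves only the phenol masked for the esterification.

Step 8
Reactants: 13 dauc-8(14)-ene-4β,6α-diol; 16 4-[(tert-butyldimethylsilyl)oxy]-3-methoxybenzoic acid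
Product: 17 4β-hydroxydauc-8(14)-en-6α-yl 4-[(tert-butyldimethylsilyl)oxy]-3-methoxybenzoate
Conditions: DCC, DMAP, CH2Cl2, rt
Reagents that add atoms: none
Why: Steglich esterification acylates only the secondary C6 hydroxyl group, since the tertiary C4 hydroxyl group next to isopropyl is inert under these conditions, and no stereocentre is touched.

Step 9
Reactants: 17 4β-hydroxydauc-8(14)-en-6α-yl 4-[(tert-butyldimethylsilyl)oxy]-3-methoxybenzoate
Product: 18 4β,9α-dihydroxydauc-8(14)-en-6α-yl 4-[(tert-butyldimethylsilyl)oxy]-3-methoxybenzoate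
Conditions: SeO2 (0.3 equiv), tBuOOH (3 equiv), CH2Cl2, 0 °C to rt
Reagents that add atoms: tert-butyl hydroperoxide, CC(C)(C)OO
Why: Riley allylic oxidation (ene reaction, then 2,3-sigmatropic shift) returns the double bond to C8=C14 and should place the hydroxyl group at C9 and not at C7, whose C–H bonds are deactivated and shielded by the neighbouring aroyloxy group, and on the α face because the β face is covered by CH3-15.

Step 10
Reactants: 18 4β,9α-dihydroxydauc-8(14)-en-6α-yl 4-[(tert-butyldimethylsilyl)oxy]-3-methoxybenzoate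
Product: 19 4β,9α-dihydroxydauc-8(14)-en-6α-yl 4-hydroxy-3-methoxybenzoate (target)
Conditions: TBAF, AcOH (1:1), THF, 0 °C
Reagents that add atoms: none
Why: Buffered fluoride cleaves the aryl silyl ether without hydrolysis or migration of the hindered benzoate and without touching the allylic alcohol, which gives the target.

Compound list
1 | 4-bromo-2-methylbut-1-ene | C=C(C)CCBr | starting material
2 | 3-ethoxycyclopent-2-en-1-one | CCOC1=CC(=O)CC1 | starting material
3 | (3-methylbut-3-en-1-yl)magnesium bromide | C=C(C)CC[Mg]Br | intermediate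
4 | bromomagnesium 3-ethoxy-1-(3-methylbut-3-en-1-yl)cyclopent-2-en-1-olate | CCOC1=CC(CCC(C)=C)(O[Mg]Br)CC1 | intermediate
5 | 3-(3-methylbut-3-en-1-yl)cyclopent-2-en-1-one | C=C(C)CCC1=CC(=O)CC1 | intermediate
6 | dimethylaluminium enolate of (S)-3-methyl-3-(3-methylbut-3-en-1-yl)cyclopentanone (C4=C5 enolate) | C=C(C)CC[C@@]1(C)CCC(O[Al](C)C)=C1 | intermediate
7 | (S)-triethyl{[3-methyl-3-(3-methylbut-3-en-1-yl)cyclopent-1-en-1-yl]oxy}silane | C=C(C)CC[C@@]1(C)CCC(O[Si](CC)(CC)CC)=C1 | intermediate
8 | (2S,3S)-2-(dimethoxymethyl)-3-methyl-3-(3-methylbut-3-en-1-yl)cyclopentan-1-one | COC(OC)[C@@H]1[C@](C)(CCC1=O)CCC(C)=C | intermediate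
9 | (1R,2R,3S)-2-(dimethoxymethyl)-3-methyl-3-(3-methylbut-3-en-1-yl)-1-(propan-2-yl)cyclopentan-1-ol | COC(OC)[C@@H]1[C@](C)(CC[C@@]1(O)C(C)C)CCC(C)=C | intermediate
10 | 1-{methoxy[(1R,2R,5S)-ring A unit of 11]methyl}-2,6-dimethylpyridinium triflate (configuration at the methoxy carbon undefined) | COC([C@@H]1[C@](C)(CC[C@@]1(O[Si](CC)(CC)CC)C(C)C)CCC(C)=C)[n+]1c(C)cccc1C.[O-]S(=O)(=O)C(F)(F)F | intermediate
11 | (1R,2R,5S)-5-methyl-5-(3-methylbut-3-en-1-yl)-2-(propan-2-yl)-2-[(triethylsilyl)oxy]cyclopentane-1-carbaldehyde | O=C[C@@H]1[C@](C)(CC[C@@]1(O[Si](CC)(CC)CC)C(C)C)CCC(C)=C | intermediate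
12 | 4β-[(triethylsilyl)oxy]dauc-8(14)-en-6α-ol; (3R,3aS,4S,8aS)-8a-methyl-6-methylidene-3-(propan-2-yl)-3-[(triethylsilyl)oxy]decahydroazulen-4-ol | C=C1C[C@H](O)[C@@H]2[C@](C)(CC[C@@]2(O[Si](CC)(CC)CC)C(C)C)CC1 | intermediate
13 | dauc-8(14)-ene-4β,6α-diol; (3R,3aS,4S,8aS)-8a-methyl-6-methylidene-3-(propan-2-yl)decahydroazulene-3,4-diol (trans-fused, 1β-CH3, 5α-H) | C=C1C[C@H](O)[C@@H]2[C@](C)(CC[C@@]2(O)C(C)C)CC1 | intermediate
14 | vanillic acid (4-hydroxy-3-methoxybenzoic acid) | COc1cc(C(=O)O)ccc1O | starting material
15 | tert-butyldimethylsilyl 4-[(tert-butyldimethylsilyl)oxy]-3-methoxybenzoate | COc1cc(C(=O)O[Si](C)(C)C(C)(C)C)ccc1O[Si](C)(C)C(C)(C)C | intermediate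
16 | 4-[(tert-butyldimethylsilyl)oxy]-3-methoxybenzoic acid | COc1cc(C(=O)O)ccc1O[Si](C)(C)C(C)(C)C | intermediate
17 | 4β-hydroxydauc-8(14)-en-6α-yl 4-[(tert-butyldimethylsilyl)oxy]-3-methoxybenzoate (3R,3aS,4S,8aS) | C=C1C[C@H](OC(=O)c2ccc(O[Si](C)(C)C(C)(C)C)c(OC)c2)[C@@H]2[C@](C)(CC[C@@]2(O)C(C)C)CC1 | intermediate
18 | 4β,9α-dihydroxydauc-8(14)-en-6α-yl 4-[(tert-butyldimethylsilyl)oxy]-3-methoxybenzoate (3R,3aS,4S,7S,8aR) | C=C1C[C@H](OC(=O)c2ccc(O[Si](C)(C)C(C)(C)C)c(OC)c2)[C@@H]2[C@](C)(CC[C@@]2(O)C(C)C)C[C@@H]1O | intermediate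
19 | (3R,3aS,4S,7S,8aR)-3,7-dihydroxy-8a-methyl-6-methylidene-3-(propan-2-yl)decahydroazulen-4-yl 4-hydroxy-3-methoxybenzoate | C=C1C[C@H](OC(=O)c2ccc(O)c(OC)c2)[C@@H]2[C@](C)(CC[C@@]2(O)C(C)C)C[C@@H]1O | target

Total step count: 10. Longest linear sequence: 9 (steps 1–6 and 8–10).

Steps most likely to fail

Step 6. Closure of the trans-fused seven-membered ring may be slow. Methyl transfer from aluminium to the aldehyde, proton loss toward C9 (double bond inside the ring) or attack on the wrong aldehyde face could then compete. The fallback replaces the pericyclic closure by a polar allylmetal closure. It sets out from aldehyde 11, which is chlorinated at the allylic position with transposition of the double bond (NCS, PhSeCl cat., CH2Cl2) to the 2-(chloromethyl)allyl aldehyde F1. CrCl2 in THF at high dilution (intramolecular Nozaki–Hiyama allylation) then joins the allylchromium terminus to C6 and fixes the double bond as the exocyclic methylene. This comes back to the route at silyl ether 12.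

Step 9. Competing hydrogen abstraction at C7, over-oxidation of the allylic alcohol to the enone, or poor facial selectivity at C9 may occur. The fallback sets out from ester 17. RhCl3·3H2O in hot ethanol moves the double bond into ring B to give the C8=C9 alkene, dauc-8-ene-4β,6α-diol 6-aroate F3. mCPBA should epoxidise this alkene on the α face, opposite to CH3-15, to give the 8α,9α-epoxide F4. Diethylaluminium 2,2,6,6-tetramethylpiperidide (from Et2AlCl and lithium 2,2,6,6-tetramethylpiperidide, toluene, 0 °C) removes a C14 proton syn to the oxirane oxygen and opens the epoxide. This comes back to the route at allylic alcohol 18 with the C9–O bond already fixed as α.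

Step 4. Enolisation of the hindered ketone, hydride transfer from the branched nucleophile, or elimination of methanol from the β-keto acetal may take over. The fallback sets out from ketone 8 and uses an sp2 nucleophile that has no transferable β-hydrogen. Prop-1-en-2-ylmagnesium bromide with CeCl3 adds from the same α face to give the isopropenyl carbinol F2. Hydroxyl-directed hydrogenation with [Ir(cod)(PCy3)(py)]PF6 and H2 (1 atm, CH2Cl2) should reduce the alkene next to the coordinating tertiary hydroxyl group faster than the remote one. This comes back to the route at alcohol 9.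

Further compounds
F1 | step 6 | (1R,2R,5S)-5-[3-(chloromethyl)but-3-en-1-yl]-5-methyl-2-(propan-2-yl)-2-[(triethylsilyl)oxy]cyclopentane-1-carbaldehyde | O=C[C@@H]1[C@](C)(CC[C@@]1(O[Si](CC)(CC)CC)C(C)C)CCC(=C)CCl
F2 | step 4 | (1S,2R,3S)-2-(dimethoxymethyl)-3-methyl-3-(3-methylbut-3-en-1-yl)-1-(prop-1-en-2-yl)cyclopentan-1-ol | COC(OC)[C@@H]1[C@](C)(CC[C@@]1(O)C(C)=C)CCC(C)=C
F3 | step 9 | 4β-hydroxydauc-8-en-6α-yl 4-[(tert-butyldimethylsilyl)oxy]-3-methoxybenzoate | CC=1C[C@H](OC(=O)c2ccc(O[Si](C)(C)C(C)(C)C)c(OC)c2)[C@@H]2[C@](C)(CC[C@@]2(O)C(C)C)CC=1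
F4 | step 9 | 8α,9α-epoxy-4β-hydroxydaucan-6α-yl 4-[(tert-butyldimethylsilyl)oxy]-3-methoxybenzoate | C[C@@]12C[C@H](OC(=O)c3ccc(O[Si](C)(C)C(C)(C)C)c(OC)c3)[C@@H]3[C@](C)(CC[C@@]3(O)C(C)C)C[C@@H]1O2
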